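**Assumption:** atom labels C1–C15 follow germacranolide numbering (ring C1–C10, lactone carbons C11–C13, C14 on C10, C15 on C4). The SMILES is read as the (6R,7S,8S,9S) isomer with a Z (ring-cis) C4=C5 bond, an E enal at C1=C10 (C2 and C9 cis) and a trans-fused 12,6-lactone.

## Retrosynthetic overview

1. Target ⇐ late oxidation of the C14 allylic alcohol and bis-isobutyrylation of the 8,9-diol, which is carried as an acetonide.
2. Ten-membered carbocycle and trans-fused α-methylene lactone ⇐ one ring-closing C6–C7 bond formation: a new chromium-catalysed, ligand-controlled intramolecular 2-(methoxycarbonyl)allylation of a (Z)-enal, which sets C6 and C7.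
3. Bromo-enoate/enal precursor ⇐ Morita–Baylis–Hillman homologation at C7 and Negishi C3–C4 coupling with a (Z)-3-iodobut-2-enyl unit made from but-2-yn-1-ol.
4. C1=C10/C14 unit ⇐ Wittig olefination of a tartrate-derived methyl ketone, then SeO2 allylic oxidation; C8 and C9 come from L-threitol acetonide.
5. Ring order: dioxolane (bought) → ten-membered ring (step 20) → γ-lactone (same step).

## Route

Step 1
Reactants: 1 (4S,5S)-2,2-dimethyl-1,3-dioxolane-4,5-dimethanol (2,3-O-isopropylidene-L-threitol)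
Product: 2 [(4S,5S)-5-{[(4-methoxybenzyl)oxy]methyl}-2,2-dimethyl-1,3-dioxolan-4-yl]methanol
Conditions: NaH (1.0 equiv), THF, 0 °C; 4-methoxybenzyl chloride (1.0 equiv), Bu4NI (cat.), 0 °C to rt
Reagents that add atoms: 4-methoxybenzyl chloride, COc1ccc(CCl)cc1
Why: Williamson mono-etherification of the monosodium alkoxide of the C2-symmetric diol needs no desymmetrisation and leaves both stereocentres (the future C8 and C9, from L-tartaric acid) untouched.

Step 2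
Reactants: 2 [(4S,5S)-5-{[(4-methoxybenzyl)oxy]methyl}-2,2-dimethyl-1,3-dioxolan-4-yl]methanol
Product: 3 (4R,5S)-5-{[(4-methoxybenzyl)oxy]methyl}-2,2-dimethyl-1,3-dioxolane-4-carbaldehyde
Conditions: TEMPO (10 mol %), PhI(OAc)2 (1.1 equiv), CH2Cl2, rt
Reagents that add atoms: none
Why: oxoammonium (TEMPO) oxidation stops at the aldehyde and the trans-dioxolane α-centre does not epimerise (the 4R label is only a priority change).

Step 3
Reactants: 3 (4R,5S)-5-{[(4-methoxybenzyl)oxy]methyl}-2,2-dimethyl-1,3-dioxolane-4-carbaldehyde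
Product: 4 1-[(4S,5S)-5-{[(4-methoxybenzyl)oxy]methyl}-2,2-dimethyl-1,3-dioxolan-4-yl]ethan-1-ol (both carbinol epimers)
Conditions: MeMgBr, THF, −78 to 0 °C
Reagents that add atoms: methylmagnesium bromide, C[Mg]Br
Why: Grignard addition installs the future C14 methyl; the new carbinol centre is destroyed in step 4, so its ratio is irrelevant.

Step 4
Reactants: 4 1-[(4S,5S)-5-{[(4-methoxybenzyl)oxy]methyl}-2,2-dimethyl-1,3-dioxolan-4-yl]ethan-1-ol
Product: 5 1-[(4R,5S)-5-{[(4-methoxybenzyl)oxy]methyl}-2,2-dimethyl-1,3-dioxolan-4-yl]ethan-1-one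
Conditions: Dess–Martin periodinane, CH2Cl2, 0 °C to rt
Reagents that add atoms: none
Why: Dess–Martin oxidation under near-neutral conditions gives the α-alkoxy methyl ketone without epimerising the trans-acetonide.

Step 5
Reactants: 6 (3-bromopropoxy)(tert-butyl)dimethylsilane
Product: 7 {3-[(tert-butyldimethylsilyl)oxy]propyl}triphenylphosphonium bromide
Conditions: PPh3, MeCN, reflux
Reagents that add atoms: triphenylphosphine, c1ccc(cc1)P(c1ccccc1)c1ccccc1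
Why: SN2 quaternisation of triphenylphosphine by a primary bromide.

Step 6
Reactants: 7 {3-[(tert-butyldimethylsilyl)oxy]propyl}triphenylphosphonium bromide; 5 1-[(4R,5S)-5-{[(4-methoxybenzyl)oxy]methyl}-2,2-dimethyl-1,3-dioxolan-4-yl]ethan-1-one
Product: 9 tert-butyl{[(3Z)-4-[(4S,5S)-5-{[(4-methoxybenzyl)oxy]methyl}-2,2-dimethyl-1,3-dioxolan-4-yl]pent-3-en-1-yl]oxy}dimethylsilane, via phosphonium ylide 8 (not isolated)
Conditions: NaN(SiMe3)2, THF, 0 °C; then 5, −78 °C to rt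
Reagents that add atoms: none
Why: Wittig olefination of an α-alkoxy ketone with an unstabilised ylide builds C1=C10 and favours the Z isomer (ylide chain cis to the alkoxy-bearing carbon); any E isomer is expected to converge to the same product in step 7.

Step 7
Reactants: 9 tert-butyl{[(3Z)-4-[(4S,5S)-5-{[(4-methoxybenzyl)oxy]methyl}-2,2-dimethyl-1,3-dioxolan-4-yl]pent-3-en-1-yl]oxy}dimethylsilane
Product: 10 (2Z)-5-[(tert-butyldimethylsilyl)oxy]-2-[(4S,5S)-5-{[(4-methoxybenzyl)oxy]methyl}-2,2-dimethyl-1,3-dioxolan-4-yl]pent-2-en-1-ol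
Conditions: SeO2 (0.3 equiv), t-BuOOH (3 equiv), salicylic acid (10 mol %), CH2Cl2, rt
Reagents that add atoms: tert-butyl hydroperoxide, CC(C)(C)OO
Why: SeO2 allylic oxidation (ene reaction, then [2,3]-sigmatropic shift) attacks the methyl on the more substituted alkene carbon, and the [2,3] step places CH2OH trans to the C2 chain, which fixes the ring-cis C1=C10 geometry needed for the enal.

Step 8
Reactants: 10 (2Z)-5-[(tert-butyldimethylsilyl)oxy]-2-[(4S,5S)-5-{[(4-methoxybenzyl)oxy]methyl}-2,2-dimethyl-1,3-dioxolan-4-yl]pent-2-en-1-ol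
Product: 11 tert-butyl{[(2Z)-5-[(tert-butyldimethylsilyl)oxy]-2-[(4S,5S)-5-{[(4-methoxybenzyl)oxy]methyl}-2,2-dimethyl-1,3-dioxolan-4-yl]pent-2-en-1-yl]oxy}diphenylsilane
Conditions: t-BuPh2SiCl, imidazole, CH2Cl2, rt
Reagents that add atoms: tert-butyl(chloro)diphenylsilane, CC(C)(C)[Si](Cl)(c1ccccc1)c1ccccc1
Why: silylation of the primary allylic alcohol with an acid-stable group that survives to step 23.

Step 9
Reactants: 11 tert-butyl{[(2Z)-5-[(tert-butyldimethylsilyl)oxy]-2-[(4S,5S)-5-{[(4-methoxybenzyl)oxy]methyl}-2,2-dimethyl-1,3-dioxolan-4-yl]pent-2-en-1-yl]oxy}diphenylsilane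
Product: 12 (3Z)-5-[(tert-butyldiphenylsilyl)oxy]-4-[(4S,5S)-5-{[(4-methoxybenzyl)oxy]methyl}-2,2-dimethyl-1,3-dioxolan-4-yl]pent-3-en-1-ol
Conditions: HF·pyridine, pyridine, THF, 0 °C
Reagents that add atoms: none
Why: buffered HF·pyridine cleaves the primary alkyl TBS ether far faster than the TBDPS ether and leaves the acetonide and PMB ether intact.

Step 10
Reactants: 12 (3Z)-5-[(tert-butyldiphenylsilyl)oxy]-4-[(4S,5S)-5-{[(4-methoxybenzyl)oxy]methyl}-2,2-dimethyl-1,3-dioxolan-4-yl]pent-3-en-1-ol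
Product: 13 tert-butyl{[(2Z)-5-iodo-2-[(4S,5S)-5-{[(4-methoxybenzyl)oxy]methyl}-2,2-dimethyl-1,3-dioxolan-4-yl]pent-2-en-1-yl]oxy}diphenylsilane
Conditions: I2, PPh3, imidazole, CH2Cl2, 0 °C
Reagents that add atoms: iodine, [I][I]
Why: Appel-type iodination of a primary alcohol under neutral conditions.

Step 11
Reactants: 14 but-2-yn-1-ol
Product: 16 (2Z)-3-iodobut-2-en-1-ol, via cyclic vinylalanate 15 (not isolated)
Conditions: NaAlH2(OCH2CH2OCH3)2, THF, 0 °C to rt; then I2, −78 to 0 °C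
Reagents that add atoms: iodine, [I][I]
Why: hydroxyl-directed trans-hydroalumination puts aluminium on C3 in a five-membered alanate, and iodinolysis with retention gives the Z vinyl iodide that encodes the ring-cis C4=C5 bond.

Step 12
Reactants: 16 (2Z)-3-iodobut-2-en-1-ol
Product: 17 tert-butyl{[(2Z)-3-iodobut-2-en-1-yl]oxy}dimethylsilane
Conditions: t-BuMe2SiCl, imidazole, CH2Cl2, rt
Reagents that add atoms: tert-butyl(chloro)dimethylsilane, CC(C)(C)[Si](C)(C)Cl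
Why: standard silylation of the allylic alcohol.

Step 13
Reactants: 13 tert-butyl{[(2Z)-5-iodo-2-[(4S,5S)-5-{[(4-methoxybenzyl)oxy]methyl}-2,2-dimethyl-1,3-dioxolan-4-yl]pent-2-en-1-yl]oxy}diphenylsilane; 17 tert-butyl{[(2Z)-3-iodobut-2-en-1-yl]oxy}dimethylsilane
Product: 19 (2Z,6Z)-1-[(tert-butyldimethylsilyl)oxy]-8-[(tert-butyldiphenylsilyl)oxy]-7-[(4S,5S)-5-{[(4-methoxybenzyl)oxy]methyl}-2,2-dimethyl-1,3-dioxolan-4-yl]-3-methylocta-2,6-diene, via alkylzinc iodide 18 (not isolated)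
Conditions: Zn dust (activated with 1,2-dibromoethane and Me3SiCl), LiCl, THF, 40 °C; then 17, PdCl2(dppf) (5 mol %), THF/N-methylpyrrolidone, 50 °C
Reagents that add atoms: none
Why: Negishi sp3–sp2 cross-coupling (zinc insertion into the primary iodide, then zerovalent palladium catalysis) forms C3–C4 with retention of the vinyl iodide geometry.

Step 14
Reactants: 19 (2Z,6Z)-1-[(tert-butyldimethylsilyl)oxy]-8-[(tert-butyldiphenylsilyl)oxy]-7-[(4S,5S)-5-{[(4-methoxybenzyl)oxy]methyl}-2,2-dimethyl-1,3-dioxolan-4-yl]-3-methylocta-2,6-diene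
Product: 20 [(4S,5S)-5-{(2Z,6Z)-8-[(tert-butyldimethylsilyl)oxy]-1-[(tert-butyldiphenylsilyl)oxy]-6-methylocta-2,6-dien-2-yl}-2,2-dimethyl-1,3-dioxolan-4-yl]methanol
Conditions: DDQ, CH2Cl2/pH 7 buffer (10:1), 0 °C
Reagents that add atoms: none
Why: oxidative PMB cleavage by DDQ is selective in the presence of silyl ethers, the acetonide and trisubstituted alkenes.

Step 15
Reactants: 20 [(4S,5S)-5-{(2Z,6Z)-8-[(tert-butyldimethylsilyl)oxy]-1-[(tert-butyldiphenylsilyl)oxy]-6-methylocta-2,6-dien-2-yl}-2,2-dimethyl-1,3-dioxolan-4-yl]methanol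
Product: 21 (4R,5S)-5-{(2Z,6Z)-8-[(tert-butyldimethylsilyl)oxy]-1-[(tert-butyldiphenylsilyl)oxy]-6-methylocta-2,6-dien-2-yl}-2,2-dimethyl-1,3-dioxolane-4-carbaldehyde
Conditions: TEMPO (10 mol %), PhI(OAc)2 (1.1 equiv), CH2Cl2, rt
Reagents that add atoms: none
Why: TEMPO oxidation gives the α-alkoxy aldehyde (future C7) without epimerisation.

Step 16
Reactants: 21 (4R,5S)-5-{(2Z,6Z)-8-[(tert-butyldimethylsilyl)oxy]-1-[(tert-butyldiphenylsilyl)oxy]-6-methylocta-2,6-dien-2-yl}-2,2-dimethyl-1,3-dioxolane-4-carbaldehyde; 22 methyl acrylate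
Product: 23 methyl 2-{[(4S,5S)-5-{(2Z,6Z)-8-[(tert-butyldimethylsilyl)oxy]-1-[(tert-butyldiphenylsilyl)oxy]-6-methylocta-2,6-dien-2-yl}-2,2-dimethyl-1,3-dioxolan-4-yl](hydroxy)methyl}prop-2-enoate (both carbinol epimers)
Conditions: methyl acrylate (5 equiv), DABCO (1 equiv), MeOH, rt, 5 d
Reagents that add atoms: none
Why: the Morita–Baylis–Hillman reaction attaches C11–C13 to C7; the carbinol configuration is irrelevant because it is lost in step 17.

Step 17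
Reactants: 23 methyl 2-{[(4S,5S)-5-{(2Z,6Z)-8-[(tert-butyldimethylsilyl)oxy]-1-[(tert-butyldiphenylsilyl)oxy]-6-methylocta-2,6-dien-2-yl}-2,2-dimethyl-1,3-dioxolan-4-yl](hydroxy)methyl}prop-2-enoate
Product: 24 methyl (2Z)-2-(bromomethyl)-3-[(4S,5S)-5-{(2Z,6Z)-8-[(tert-butyldimethylsilyl)oxy]-1-[(tert-butyldiphenylsilyl)oxy]-6-methylocta-2,6-dien-2-yl}-2,2-dimethyl-1,3-dioxolan-4-yl]prop-2-enoate
Conditions: N-bromosuccinimide, Me2S, CH2Cl2, 0 °C to rt
Reagents that add atoms: N-bromosuccinimide, O=C1CCC(=O)N1Br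
Why: Corey–Kim-type activation of the alcohol followed by SN2' attack of bromide gives the thermodynamically preferred (Z)-2-(bromomethyl)enoate.

Step 18
Reactants: 24 methyl (2Z)-2-(bromomethyl)-3-[(4S,5S)-5-{(2Z,6Z)-8-[(tert-butyldimethylsilyl)oxy]-1-[(tert-butyldiphenylsilyl)oxy]-6-methylocta-2,6-dien-2-yl}-2,2-dimethyl-1,3-dioxolan-4-yl]prop-2-enoate
Product: 25 methyl (2Z)-2-(bromomethyl)-3-[(4S,5S)-5-{(2Z,6Z)-1-[(tert-butyldiphenylsilyl)oxy]-8-hydroxy-6-methylocta-2,6-dien-2-yl}-2,2-dimethyl-1,3-dioxolan-4-yl]prop-2-enoate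
Conditions: AcOH/THF/H2O (3:1:1), rt
Reagents that add atoms: none
Why: mild aqueous acetic acid removes the primary allylic TBS ether while the TBDPS ether, acetonide and allylic bromide survive.

Step 19
Reactants: 25 methyl (2Z)-2-(bromomethyl)-3-[(4S,5S)-5-{(2Z,6Z)-1-[(tert-butyldiphenylsilyl)oxy]-8-hydroxy-6-methylocta-2,6-dien-2-yl}-2,2-dimethyl-1,3-dioxolan-4-yl]prop-2-enoate
Product: 26 methyl (2Z)-2-(bromomethyl)-3-[(4S,5S)-5-{(2Z,6Z)-1-[(tert-butyldiphenylsilyl)oxy]-6-methyl-8-oxoocta-2,6-dien-2-yl}-2,2-dimethyl-1,3-dioxolan-4-yl]prop-2-enoate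
Conditions: TEMPO (10 mol %), PhI(OAc)2 (1.1 equiv), CH2Cl2, 0 °C to rt
Reagents that add atoms: none
Why: TEMPO/PhI(OAc)2 oxidises the allylic alcohol to the (Z)-enal without Z to E isomerisation and without touching the allylic bromide.

Step 20
Reactants: 26 methyl (2Z)-2-(bromomethyl)-3-[(4S,5S)-5-{(2Z,6Z)-1-[(tert-butyldiphenylsilyl)oxy]-6-methyl-8-oxoocta-2,6-dien-2-yl}-2,2-dimethyl-1,3-dioxolan-4-yl]prop-2-enoate
Product: 29 (6R,7S,8S,9S)-14-[(tert-butyldiphenylsilyl)oxy]-8,9-(isopropylidenedioxy)germacra-1(10)Z,4Z,11(13)-trien-12,6-olide (trans-fused lactone), via trimethylsilyl ether 27 (not isolated), via hydroxy ester 28 (not isolated)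
Conditions: CrCl2 (15 mol %), (S,S)-3,6-di-tert-butyl-1,8-bis(4-isopropyl-4,5-dihydro-1,3-oxazol-2-yl)-9H-carbazole (18 mol %; the antipode is used if it proves to be the matched one), i-Pr2NEt (30 mol %), Mn powder (3 equiv), Me3SiCl (2 equiv), THF, 25 °C, 26 added over 12 h to 2 mM; then 0.5 M HCl, THF, 0 °C
Reagents that add atoms: none
Why: Proposed new method: chromium-catalysed, ligand-controlled ring-closing 2-(methoxycarbonyl)allylation; divalent chromium reduces the allylic bromide to an allyl–chromium species (trivalent chromium) held by the tridentate carbazole bis(oxazoline), the E and Z allyl forms equilibrate, and C7 (the γ-carbon) adds to the C6 aldehyde through a closed chair transition state with the C8 branch pseudo-equatorial, which gives the 6,7-anti (trans-lactone) relationship, while the ligand shields one aldehyde face so that Si-face attack sets 6R and therefore 7S, expected to be reinforced by the substrate's own preference for attack anti to the C8–C9 bond; Me3SiCl frees the chromium alkoxide, Mn returns it to divalent chromium, and acid work-up desilylates and lactonises; the closest known reactions are the intermolecular chromium-catalysed enantioselective 2-(alkoxycarbonyl)allylation of aldehydes to α-methylene-γ-butyrolactones and the stoichiometric CrCl2 Nozaki–Hiyama–Kishi macrocyclisation used for germacrane rings, and what is new is the catalytic, catalyst-controlled closure of a ten-membered ring with a γ-branched, δ-oxygenated bromide.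

Step 21
Reactants: 29 (6R,7S,8S,9S)-14-[(tert-butyldiphenylsilyl)oxy]-8,9-(isopropylidenedioxy)germacra-1(10)Z,4Z,11(13)-trien-12,6-olide
Product: 30 (6R,7R,8S,9S)-14-[(tert-butyldiphenylsilyl)oxy]-8,9-dihydroxygermacra-1(10)Z,4Z,11(13)-trien-12,6-olide (the C7 label changes by priority rules only)
Conditions: 80% aq. AcOH, 50 °C
Reagents that add atoms: none
Why: aqueous acetic acid hydrolyses the dioxolane while the TBDPS ether and the α-methylene lactone are stable; no stereocentre is affected.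

Step 22
Reactants: 30 (6R,7R,8S,9S)-14-[(tert-butyldiphenylsilyl)oxy]-8,9-dihydroxygermacra-1(10)Z,4Z,11(13)-trien-12,6-olide
Product: 31 (6R,7S,8S,9S)-14-[(tert-butyldiphenylsilyl)oxy]-8,9-bis(2-methylpropanoyloxy)germacra-1(10)Z,4Z,11(13)-trien-12,6-olide
Conditions: (i-PrCO)2O, DMAP (cat.), pyridine, 0 °C to rt
Reagents that add atoms: isobutyric anhydride, CC(C)C(=O)OC(=O)C(C)C
Why: DMAP-catalysed acylation esterifies both secondary alcohols.

Step 23
Reactants: 31 (6R,7S,8S,9S)-14-[(tert-butyldiphenylsilyl)oxy]-8,9-bis(2-methylpropanoyloxy)germacra-1(10)Z,4Z,11(13)-trien-12,6-olide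
Product: 32 (6R,7S,8S,9S)-14-hydroxy-8,9-bis(2-methylpropanoyloxy)germacra-1(10)Z,4Z,11(13)-trien-12,6-olide
Conditions: HF·pyridine, pyridine, THF, 0 °C to rt
Reagents that add atoms: none
Why: HF·pyridine removes the TBDPS group under mildly acidic conditions that avoid acyl migration and Michael addition to the α-methylene lactone.

Step 24
Reactants: 32 (6R,7S,8S,9S)-14-hydroxy-8,9-bis(2-methylpropanoyloxy)germacra-1(10)Z,4Z,11(13)-trien-12,6-olide
Product: 33 (3aS,4S,5S,6E,10Z,11aR)-6-formyl-10-methyl-3-methylidene-2-oxo-2,3,3a,4,5,8,9,11a-octahydrocyclodeca[b]furan-4,5-diyl bis(2-methylpropanoate) (target CNP0305839.3)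
Conditions: TEMPO (10 mol %), PhI(OAc)2 (1.1 equiv), CH2Cl2, rt
Reagents that add atoms: none
Why: chemoselective oxidation of the primary allylic alcohol gives the conjugated (E)-enal, the thermodynamically preferred geometry, and completes the target.

## Compound list

1 | (4S,5S)-2,2-dimethyl-1,3-dioxolane-4,5-dimethanol (2,3-O-isopropylidene-L-threitol) | OC[C@@H]1OC(C)(C)O[C@H]1CO | starting material
2 | [(4S,5S)-5-{[(4-methoxybenzyl)oxy]methyl}-2,2-dimethyl-1,3-dioxolan-4-yl]methanol | OC[C@@H]1OC(C)(C)O[C@H]1COCc1ccc(OC)cc1 | intermediate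
3 | (4R,5S)-5-{[(4-methoxybenzyl)oxy]methyl}-2,2-dimethyl-1,3-dioxolane-4-carbaldehyde | O=C[C@@H]1OC(C)(C)O[C@H]1COCc1ccc(OC)cc1 | intermediate
4 | 1-[(4S,5S)-5-{[(4-methoxybenzyl)oxy]methyl}-2,2-dimethyl-1,3-dioxolan-4-yl]ethan-1-ol (both carbinol epimers) | CC(O)[C@@H]1OC(C)(C)O[C@H]1COCc1ccc(OC)cc1 | intermediate
5 | 1-[(4R,5S)-5-{[(4-methoxybenzyl)oxy]methyl}-2,2-dimethyl-1,3-dioxolan-4-yl]ethan-1-one | CC(=O)[C@@H]1OC(C)(C)O[C@H]1COCc1ccc(OC)cc1 | intermediate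
6 | (3-bromopropoxy)(tert-butyl)dimethylsilane | CC(C)(C)[Si](C)(C)OCCCBr | starting material
7 | {3-[(tert-butyldimethylsilyl)oxy]propyl}triphenylphosphonium bromide | CC(C)(C)[Si](C)(C)OCCC[P+](c1ccccc1)(c1ccccc1)c1ccccc1.[Br-] | intermediate
8 | {3-[(tert-butyldimethylsilyl)oxy]propylidene}triphenylphosphorane (ylide, not isolated) | CC(C)(C)[Si](C)(C)OCCC=P(c1ccccc1)(c1ccccc1)c1ccccc1 | intermediate
9 | tert-butyl{[(3Z)-4-[(4S,5S)-5-{[(4-methoxybenzyl)oxy]methyl}-2,2-dimethyl-1,3-dioxolan-4-yl]pent-3-en-1-yl]oxy}dimethylsilane | C/C(=C/CCO[Si](C)(C)C(C)(C)C)[C@@H]1OC(C)(C)O[C@H]1COCc1ccc(OC)cc1 | intermediate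
10 | (2Z)-5-[(tert-butyldimethylsilyl)oxy]-2-[(4S,5S)-5-{[(4-methoxybenzyl)oxy]methyl}-2,2-dimethyl-1,3-dioxolan-4-yl]pent-2-en-1-ol | OC/C(=C/CCO[Si](C)(C)C(C)(C)C)[C@@H]1OC(C)(C)O[C@H]1COCc1ccc(OC)cc1 | intermediate
11 | tert-butyl{[(2Z)-5-[(tert-butyldimethylsilyl)oxy]-2-[(4S,5S)-5-{[(4-methoxybenzyl)oxy]methyl}-2,2-dimethyl-1,3-dioxolan-4-yl]pent-2-en-1-yl]oxy}diphenylsilane | CC(C)(C)[Si](c1ccccc1)(c1ccccc1)OC/C(=C/CCO[Si](C)(C)C(C)(C)C)[C@@H]1OC(C)(C)O[C@H]1COCc1ccc(OC)cc1 | intermediate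
12 | (3Z)-5-[(tert-butyldiphenylsilyl)oxy]-4-[(4S,5S)-5-{[(4-methoxybenzyl)oxy]methyl}-2,2-dimethyl-1,3-dioxolan-4-yl]pent-3-en-1-ol | OCC/C=C(/CO[Si](c1ccccc1)(c1ccccc1)C(C)(C)C)[C@@H]1OC(C)(C)O[C@H]1COCc1ccc(OC)cc1 | intermediate
13 | tert-butyl{[(2Z)-5-iodo-2-[(4S,5S)-5-{[(4-methoxybenzyl)oxy]methyl}-2,2-dimethyl-1,3-dioxolan-4-yl]pent-2-en-1-yl]oxy}diphenylsilane | ICC/C=C(/CO[Si](c1ccccc1)(c1ccccc1)C(C)(C)C)[C@@H]1OC(C)(C)O[C@H]1COCc1ccc(OC)cc1 | intermediate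
14 | but-2-yn-1-ol | CC#CCO | starting material
15 | sodium 2,2-bis(2-methoxyethoxy)-3-methyl-2,5-dihydro-1,2-oxaaluminol-2-uide (cyclic vinylalanate, not isolated) | CC1=CCO[Al-]1(OCCOC)OCCOC.[Na+] | intermediate
16 | (2Z)-3-iodobut-2-en-1-ol | C/C(I)=C/CO | intermediate
17 | tert-butyl{[(2Z)-3-iodobut-2-en-1-yl]oxy}dimethylsilane | C/C(I)=C/CO[Si](C)(C)C(C)(C)C | intermediate
18 | iodo{(3Z)-5-[(tert-butyldiphenylsilyl)oxy]-4-[(4S,5S)-5-{[(4-methoxybenzyl)oxy]methyl}-2,2-dimethyl-1,3-dioxolan-4-yl]pent-3-en-1-yl}zinc (not isolated) | I[Zn]CC/C=C(/CO[Si](c1ccccc1)(c1ccccc1)C(C)(C)C)[C@@H]1OC(C)(C)O[C@H]1COCc1ccc(OC)cc1 | intermediate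
19 | (2Z,6Z)-1-[(tert-butyldimethylsilyl)oxy]-8-[(tert-butyldiphenylsilyl)oxy]-7-[(4S,5S)-5-{[(4-methoxybenzyl)oxy]methyl}-2,2-dimethyl-1,3-dioxolan-4-yl]-3-methylocta-2,6-diene | CC(C)(C)[Si](C)(C)OC/C=C(/C)CC/C=C(/CO[Si](c1ccccc1)(c1ccccc1)C(C)(C)C)[C@@H]1OC(C)(C)O[C@H]1COCc1ccc(OC)cc1 | intermediate
20 | [(4S,5S)-5-{(2Z,6Z)-8-[(tert-butyldimethylsilyl)oxy]-1-[(tert-butyldiphenylsilyl)oxy]-6-methylocta-2,6-dien-2-yl}-2,2-dimethyl-1,3-dioxolan-4-yl]methanol | CC(C)(C)[Si](C)(C)OC/C=C(/C)CC/C=C(/CO[Si](c1ccccc1)(c1ccccc1)C(C)(C)C)[C@@H]1OC(C)(C)O[C@H]1CO | intermediate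
21 | (4R,5S)-5-{(2Z,6Z)-8-[(tert-butyldimethylsilyl)oxy]-1-[(tert-butyldiphenylsilyl)oxy]-6-methylocta-2,6-dien-2-yl}-2,2-dimethyl-1,3-dioxolane-4-carbaldehyde | CC(C)(C)[Si](C)(C)OC/C=C(/C)CC/C=C(/CO[Si](c1ccccc1)(c1ccccc1)C(C)(C)C)[C@@H]1OC(C)(C)O[C@H]1C=O | intermediate
22 | methyl acrylate | C=CC(=O)OC | starting material
23 | methyl 2-{[(4S,5S)-5-{(2Z,6Z)-8-[(tert-butyldimethylsilyl)oxy]-1-[(tert-butyldiphenylsilyl)oxy]-6-methylocta-2,6-dien-2-yl}-2,2-dimethyl-1,3-dioxolan-4-yl](hydroxy)methyl}prop-2-enoate (both carbinol epimers) | CC(C)(C)[Si](C)(C)OC/C=C(/C)CC/C=C(/CO[Si](c1ccccc1)(c1ccccc1)C(C)(C)C)[C@@H]1OC(C)(C)O[C@H]1C(O)C(=C)C(=O)OC | intermediate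
24 | methyl (2Z)-2-(bromomethyl)-3-[(4S,5S)-5-{(2Z,6Z)-8-[(tert-butyldimethylsilyl)oxy]-1-[(tert-butyldiphenylsilyl)oxy]-6-methylocta-2,6-dien-2-yl}-2,2-dimethyl-1,3-dioxolan-4-yl]prop-2-enoate | CC(C)(C)[Si](C)(C)OC/C=C(/C)CC/C=C(/CO[Si](c1ccccc1)(c1ccccc1)C(C)(C)C)[C@@H]1OC(C)(C)O[C@H]1/C=C(/C(=O)OC)CBr | intermediate
25 | methyl (2Z)-2-(bromomethyl)-3-[(4S,5S)-5-{(2Z,6Z)-1-[(tert-butyldiphenylsilyl)oxy]-8-hydroxy-6-methylocta-2,6-dien-2-yl}-2,2-dimethyl-1,3-dioxolan-4-yl]prop-2-enoate | OC/C=C(/C)CC/C=C(/CO[Si](c1ccccc1)(c1ccccc1)C(C)(C)C)[C@@H]1OC(C)(C)O[C@H]1/C=C(/C(=O)OC)CBr | intermediate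
26 | methyl (2Z)-2-(bromomethyl)-3-[(4S,5S)-5-{(2Z,6Z)-1-[(tert-butyldiphenylsilyl)oxy]-6-methyl-8-oxoocta-2,6-dien-2-yl}-2,2-dimethyl-1,3-dioxolan-4-yl]prop-2-enoate | O=C/C=C(/C)CC/C=C(/CO[Si](c1ccccc1)(c1ccccc1)C(C)(C)C)[C@@H]1OC(C)(C)O[C@H]1/C=C(/C(=O)OC)CBr | intermediate
27 | 6-O-trimethylsilyl ether of hydroxy ester 28 (same configuration, not isolated) | C=C(C(=O)OC)[C@H]1[C@H](O[Si](C)(C)C)/C=C(/C)CC/C=C(/CO[Si](c2ccccc2)(c2ccccc2)C(C)(C)C)[C@@H]2OC(C)(C)O[C@@H]12 | intermediate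
28 | methyl (6R,7S,8S,9S)-14-[(tert-butyldiphenylsilyl)oxy]-6-hydroxy-8,9-(isopropylidenedioxy)germacra-1(10)Z,4Z,11(13)-trien-12-oate (not isolated) | C=C(C(=O)OC)[C@H]1[C@H](O)/C=C(/C)CC/C=C(/CO[Si](c2ccccc2)(c2ccccc2)C(C)(C)C)[C@@H]2OC(C)(C)O[C@@H]12 | intermediate
29 | (6R,7S,8S,9S)-14-[(tert-butyldiphenylsilyl)oxy]-8,9-(isopropylidenedioxy)germacra-1(10)Z,4Z,11(13)-trien-12,6-olide (trans-fused lactone) | C=C1C(=O)O[C@@H]2/C=C(/C)CC/C=C(/CO[Si](c3ccccc3)(c3ccccc3)C(C)(C)C)[C@@H]3OC(C)(C)O[C@H]3[C@@H]12 | intermediate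
30 | (6R,7R,8S,9S)-14-[(tert-butyldiphenylsilyl)oxy]-8,9-dihydroxygermacra-1(10)Z,4Z,11(13)-trien-12,6-olide (same spatial arrangement as 29) | C=C1C(=O)O[C@@H]2/C=C(/C)CC/C=C(/CO[Si](c3ccccc3)(c3ccccc3)C(C)(C)C)[C@H](O)[C@@H](O)[C@@H]12 | intermediate
31 | (6R,7S,8S,9S)-14-[(tert-butyldiphenylsilyl)oxy]-8,9-bis(2-methylpropanoyloxy)germacra-1(10)Z,4Z,11(13)-trien-12,6-olide | C=C1C(=O)O[C@@H]2/C=C(/C)CC/C=C(/CO[Si](c3ccccc3)(c3ccccc3)C(C)(C)C)[C@H](OC(=O)C(C)C)[C@@H](OC(=O)C(C)C)[C@@H]12 | intermediate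
32 | (6R,7S,8S,9S)-14-hydroxy-8,9-bis(2-methylpropanoyloxy)germacra-1(10)Z,4Z,11(13)-trien-12,6-olide | C=C1C(=O)O[C@@H]2/C=C(/C)CC/C=C(/CO)[C@H](OC(=O)C(C)C)[C@@H](OC(=O)C(C)C)[C@@H]12 | intermediate
33 | (3aS,4S,5S,6E,10Z,11aR)-6-formyl-10-methyl-3-methylidene-2-oxo-2,3,3a,4,5,8,9,11a-octahydrocyclodeca[b]furan-4,5-diyl bis(2-methylpropanoate) | C=C1C(=O)O[C@@H]2/C=C(/C)CC/C=C(/C=O)[C@H](OC(=O)C(C)C)[C@@H](OC(=O)C(C)C)[C@@H]12 | target

## Step count and risks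

Total step count: 24. Longest linear sequence: 21 steps (1 → 33 through steps 1–4, 6–10 and 13–24).

**Three steps most likely to fail**

Step 20 (the proposed new macrocyclisation). The risks are oligomerisation, 1,4-elimination of the C8 oxygen from the allylchromium species, and a mismatched ligand/substrate pairing. The fallback uses known chemistry, sets out from bromo enal 26 and comes back at lactone 29. Catalyst control is given up and the ring is closed by the classical stoichiometric Nozaki–Hiyama–Kishi allylation under substrate control (CrCl2, 8 equiv, THF/DMF, 2 mM, rt; then dilute HCl), the established way to close germacranolide rings. Any 29 formed is used directly. If the aldehyde is attacked on the other face, the product is the cis-fused C6 epimer (6S,7S,8S,9S)-14-[(tert-butyldiphenylsilyl)oxy]-8,9-(isopropylidenedioxy)germacra-1(10)Z,4Z,11(13)-trien-12,6-olide F1. This is opened with LiOH (THF/H2O, 0 °C) to the hydroxy acid (6S,7S,8S,9S)-14-[(tert-butyldiphenylsilyl)oxy]-6-hydroxy-8,9-(isopropylidenedioxy)germacra-1(10)Z,4Z,11(13)-trien-12-oic acid F2. Mitsunobu lactonisation (PPh3, diisopropyl azodicarboxylate, toluene, high dilution) then re-closes it with inversion at C6 to give 29. This repair only covers a wrong C6; a wrong C7 cannot be corrected this way.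

Step 7 (SeO2 oxidation). The alkene is deactivated by the neighbouring acetonide oxygen, so conversion and site selectivity may be poor. The fallback sets out from aldehyde 3 and comes back at allylic alcohol 10, replacing steps 3 to 7 by an alkyne route. Dimethyl (1-diazo-2-oxopropyl)phosphonate with K2CO3 in MeOH converts 3 into the alkyne (4S,5S)-4-ethynyl-5-{[(4-methoxybenzyl)oxy]methyl}-2,2-dimethyl-1,3-dioxolane F3. n-BuLi, BF3·OEt2 and oxirane give the homopropargylic alcohol 4-[(4S,5S)-5-{[(4-methoxybenzyl)oxy]methyl}-2,2-dimethyl-1,3-dioxolan-4-yl]but-3-yn-1-ol F4. t-BuMe2SiCl and imidazole give the silyl ether tert-butyl({4-[(4S,5S)-5-{[(4-methoxybenzyl)oxy]methyl}-2,2-dimethyl-1,3-dioxolan-4-yl]but-3-yn-1-yl}oxy)dimethylsilane F5. Bu3SnH with PdCl2(PPh3)2 adds syn and places tin on the alkyne carbon next to the oxygenated carbon, giving the vinylstannane tributyl{(1E)-4-[(tert-butyldimethylsilyl)oxy]-1-[(4R,5S)-5-{[(4-methoxybenzyl)oxy]methyl}-2,2-dimethyl-1,3-dioxolan-4-yl]but-1-en-1-yl}stannane F6. Tin–lithium exchange (n-BuLi, THF, −78 °C) and trapping with paraformaldehyde give 10 with retention of the double-bond geometry.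

Step 16 (Morita–Baylis–Hillman reaction). The hindered α-alkoxy aldehyde may react very slowly. The fallback sets out from aldehyde 21 and comes back at adduct 23, replacing amine catalysis by a preformed nucleophile (vinylalumination). i-Bu2AlH and N-methylmorpholine N-oxide with methyl propiolate (THF, 0 °C) generate the vinylaluminium reagent [1-(methoxycarbonyl)ethenyl]bis(2-methylpropyl)aluminium F7, which adds to 21 and gives 23 after aqueous work-up.

## Further compounds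

F1 | step 20 | (6S,7S,8S,9S)-14-[(tert-butyldiphenylsilyl)oxy]-8,9-(isopropylidenedioxy)germacra-1(10)Z,4Z,11(13)-trien-12,6-olide (cis-fused C6 epimer of 29) | C=C1C(=O)O[C@H]2/C=C(/C)CC/C=C(/CO[Si](c3ccccc3)(c3ccccc3)C(C)(C)C)[C@@H]3OC(C)(C)O[C@H]3[C@@H]12
F2 | step 20 | (6S,7S,8S,9S)-14-[(tert-butyldiphenylsilyl)oxy]-6-hydroxy-8,9-(isopropylidenedioxy)germacra-1(10)Z,4Z,11(13)-trien-12-oic acid | C=C(C(=O)O)[C@H]1[C@@H](O)/C=C(/C)CC/C=C(/CO[Si](c2ccccc2)(c2ccccc2)C(C)(C)C)[C@@H]2OC(C)(C)O[C@@H]12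
F3 | step 7 | (4S,5S)-4-ethynyl-5-{[(4-methoxybenzyl)oxy]methyl}-2,2-dimethyl-1,3-dioxolane | C#C[C@@H]1OC(C)(C)O[C@H]1COCc1ccc(OC)cc1
F4 | step 7 | 4-[(4S,5S)-5-{[(4-methoxybenzyl)oxy]methyl}-2,2-dimethyl-1,3-dioxolan-4-yl]but-3-yn-1-ol | OCCC#C[C@@H]1OC(C)(C)O[C@H]1COCc1ccc(OC)cc1
F5 | step 7 | tert-butyl({4-[(4S,5S)-5-{[(4-methoxybenzyl)oxy]methyl}-2,2-dimethyl-1,3-dioxolan-4-yl]but-3-yn-1-yl}oxy)dimethylsilane | CC(C)(C)[Si](C)(C)OCCC#C[C@@H]1OC(C)(C)O[C@H]1COCc1ccc(OC)cc1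
F6 | step 7 | tributyl{(1E)-4-[(tert-butyldimethylsilyl)oxy]-1-[(4R,5S)-5-{[(4-methoxybenzyl)oxy]methyl}-2,2-dimethyl-1,3-dioxolan-4-yl]but-1-en-1-yl}stannane | CCCC[Sn](CCCC)(CCCC)/C(=C/CCO[Si](C)(C)C(C)(C)C)[C@@H]1OC(C)(C)O[C@H]1COCc1ccc(OC)cc1
F7 | step 16 | [1-(methoxycarbonyl)ethenyl]bis(2-methylpropyl)aluminium | C=C(C(=O)OC)[Al](CC(C)C)CC(C)C
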